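**Retrosynthetic overview**

1. Labels: the backbone is C1 (CO2H)–C2–C3–C4–C5 (CHO). C2 carries the 6-oxohept-1-en-2-yl group. C3 carries Ca, the formyl-bearing alkene carbon, which is double-bonded to Cb of the 5,5-dimethyl-2,5-dihydrofuran (ring F).
2. Enabling feature: C1(=O)–C2–C3–Ca–CHO is a 1,5-dicarbonyl chain, the seco form of a 3,4-dihydro-2H-pyran-2-one (temporary ring P: O, C1, C2, C3, Ca, formyl C). Ca is also the central carbon of a masked 1,3-dicarbonyl (formyl C plus the enol-ether carbon Cb of ring F).
3. Last disconnection: acid-triggered ring switch of a ring P enol lactone. The tertiary alcohol closes onto the Cb ketone and water opens the enol ester, which gives ring F, CO2H and CHO. The acetal and ketal fall in the same step.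
4. Key disconnection C3–Ca: an achiral 2-alkenyl dienoic acid and an achiral (Z)-enynone are tied as an enol ester. A chiral carbene then rearranges it (Ireland–Coates Claisen type), setting C3, C2 and ring P in one flask.
5. The acid comes from a three-component allenoate coupling, and the enynone from 2-methylbut-3-yn-2-ol. Ring order: dioxolane (purchased), then ring P (step 9), then ring F (step 10, in which ring P and the dioxolane are opened).

Key step: step 9

Assumption: the sense of induction of the chiral carbene on this α-branched acyl azolium is taken to give the (3S) centre with the (5aR,10bS) salt. If the opposite face is attacked, the equally available (5aS,10bR) salt is used with nothing else changed.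

**Step 1**
Reactants: 1 3,3-diethoxypropan-1-ol
Product: 2 3,3-diethoxypropanal
Conditions: 2-iodoxybenzoic acid, DMSO–THF, rt
Reagents that add atoms: none
Why: Hypervalent-iodine oxidation of a primary alcohol stops at the aldehyde under near-neutral conditions, so the elimination-prone β-acetal aldehyde should survive and is used crude.

**Step 2**
Reactants: 3 2-(3-chloropropyl)-2-methyl-1,3-dioxolane; 4 ethyl buta-2,3-dienoate; 2 3,3-diethoxypropanal
Product: 7 ethyl 2-(3,3-diethoxy-1-hydroxypropyl)-3-methylidene-6-(2-methyl-1,3-dioxolan-2-yl)hexanoate (racemic diastereomer mixture), via Grignard reagent 5 (not isolated), via magnesium dienolate 6 (not isolated)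
Conditions: Mg, THF, 50 °C; then 4, Fe(acac)3 (5 mol %), toluene–THF, −78 °C; then 2, −78 °C; aq. NH4Cl
Reagents that add atoms: none
Why: Iron-catalysed conjugate addition of a Grignard reagent to the central carbon of a 2,3-allenoate gives a magnesium 1,3-dienolate that adds to the aldehyde through its α-carbon (tandem conjugate addition–aldol), which installs the 1,1-disubstituted alkene directly; the two new stereocentres form unselectively and are erased in step 3.

**Step 3**
Reactants: 7 aldol adduct
Product: 9 ethyl (2E)-5,5-diethoxy-2-[5-(2-methyl-1,3-dioxolan-2-yl)pent-1-en-2-yl]pent-2-enoate, via mesylate 8 (not isolated)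
Conditions: MeSO2Cl, Et3N, CH2Cl2, 0 °C; then 1,8-diazabicyclo[5.4.0]undec-7-ene (DBU), 0 °C to rt
Reagents that add atoms: none
Why: Mesylation followed by E1cB elimination through the doubly activated (ester and allyl) α-C–H gives the conjugated enoate, and the carbanion mechanism should favour the (E)-isomer, with the chain anti to the coplanar ester.

**Step 4**
Reactants: 9 dienoate
Product: 11 (2E)-5,5-diethoxy-2-[5-(2-methyl-1,3-dioxolan-2-yl)pent-1-en-2-yl]pent-2-enoic acid, via lithium carboxylate 10 (not isolated)
Conditions: LiOH·H2O, THF–MeOH–H2O, 40 °C; then 0.5 M HCl to pH 4–5, 0 °C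
Reagents that add atoms: lithium hydroxide, [Li+].[OH-]
Why: Ester saponification leaves the acetal, ketal and diene untouched, and cold, mild acidification keeps both acetals intact.

**Step 5**
Reactants: 12 2-methylbut-3-yn-2-ol
Product: 13 triethyl[(2-methylbut-3-yn-2-yl)oxy]silane
Conditions: Et3SiCl, imidazole, 4-(dimethylamino)pyridine (5 mol %), DMF, rt
Reagents that add atoms: chlorotriethylsilane, CC[Si](Cl)(CC)CC
Why: Standard silylation of an unhindered propargylic tertiary alcohol; the triethylsilyl ether withstands bases, hydrogenation and carbenes but is acid-labile for step 10.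

**Step 6**
Reactants: 13 silyl ether; 14 N-methoxy-N-methylcarbamoyl chloride
Product: 16 N-methoxy-N,4-dimethyl-4-[(triethylsilyl)oxy]pent-2-ynamide, via lithium acetylide 15 (not isolated)
Conditions: n-BuLi, THF, −78 °C; then 14, −78 °C to 0 °C
Reagents that add atoms: none
Why: Acylation of a lithium acetylide with the carbamoyl chloride gives the alkynyl N-methoxy-N-methylamide in one step, and that amide does not react further with the acetylide.

**Step 7**
Reactants: 16 ynamide
Product: 17 (2Z)-N-methoxy-N,4-dimethyl-4-[(triethylsilyl)oxy]pent-2-enamide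
Conditions: H2 (1 atm), Pd/CaCO3 poisoned with Pb(OAc)2, quinoline, EtOAc, rt
Reagents that add atoms: none
Why: syn-Semihydrogenation of the alkyne on the poisoned palladium surface sets the Z alkene that later allows ring F to close.

**Step 8**
Reactants: 17 (Z)-enamide; 18 ethynylmagnesium bromide
Product: 20 (4Z)-6-methyl-6-[(triethylsilyl)oxy]hept-4-en-1-yn-3-one, via chelated adduct 19 (not isolated)
Conditions: 18 (0.5 M in THF), THF, −20 to 0 °C; inverse quench into cold aq. NaHSO4
Reagents that add atoms: none
Why: Ketone synthesis from an N-methoxy-N-methylamide, in which the chelated tetrahedral adduct prevents over-addition and the cold acidic inverse quench protonates the released amine before it can add to the ynone.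

**Step 9**
Reactants: 11 dienoic acid; 20 (Z)-enynone
Product: 22 (3R,4S)-4-(2,2-diethoxyethyl)-5-{(2Z)-4-methyl-4-[(triethylsilyl)oxy]pent-2-enoyl}-3-[5-(2-methyl-1,3-dioxolan-2-yl)pent-1-en-2-yl]-3,4-dihydro-2H-pyran-2-one, via enol ester 21 (not isolated)
Conditions: N-methylmorpholine (10 mol %), toluene, 0 °C to rt; then (5aR,10bS)-2-mesityl-5a,10b-dihydro-4H,6H-indeno[2,1-b][1,2,4]triazolo[4,3-d][1,4]oxazin-2-ium chloride (10 mol %), KN(SiMe3)2 (9 mol %), 4 Å molecular sieves, rt to 40 °C; finally DBU (10 mol %), rt
Reagents that add atoms: none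
Why: N-Methylmorpholine catalyses conjugate addition of acid 11 to the terminal alkyne carbon of 20, and the vinylogous-anhydride C–O bond of the resulting enol ester 21 is cleaved by the triazolylidene into an α,β-unsaturated acyl azolium and the formyl-enone enolate, which recombine by 1,2-addition and [3,3] shift (formally a Michael addition) so that the central enolate carbon Ca bonds to C3. Proton transfer to C2 regenerates an acyl azolium that acylates the formyl enol oxygen, which closes temporary ring P by 6-exo-trig lactonisation and releases the carbene. The closest known reaction type is the carbene-catalysed Ireland–Coates Claisen-type rearrangement of α,β-unsaturated enol esters to 3,4-dihydropyran-2-ones, which is known for α,β-disubstituted acyl parts and for enolates of formyl carbonyl compounds, and the related acyl azolium/1,3-dicarbonyl annulation is known in enantioselective form with aminoindanol-derived triazolylidenes. C3 is set by catalyst control, because the indane wall of the carbene shields one face of the planar acyl azolium. C2 is set by substrate control, because its acidic α-proton equilibrates under DBU to the 3,4-trans (diaxial) lactone, which avoids both the gauche contact of the two large groups and A(1,2) strain with the 5-acyl group. The step needs attack at C3 only and C- rather than O-bonding: the 1,1-disubstituted alkene on C2 is cross-conjugated and not activated by the acyl azolium, the β-carbon of the Z-enone is shielded by the adjacent quaternary silyloxy carbon, and O-attack is reversible.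

**Step 10**
Reactants: 22 ring P lactone
Product: 25 (2R,3S)-3-[(E)-(5,5-dimethylfuran-2(5H)-ylidene)(formyl)methyl]-5-oxo-2-(6-oxohept-1-en-2-yl)pentanoic acid, via hemiketal lactone 23 (not isolated), via bis-acetal acid 24 (not isolated)
Conditions: 1 M aq. HCl–THF (1:3), 0 °C to rt
Reagents that add atoms: water, O
Why: Acid removes the silyl ether so that the (Z)-γ-hydroxy enone closes 5-exo-trig to hemiketal 23, whose ionisation to a 2H-furanium ion and capture of water at the enol-ester carbon gives an acylal that collapses to CO2H, CHO and ring F (enol-ester hydrolysis plus cyclodehydration of a hydroxy-1,3-dicarbonyl to a vinylogous ester), while the acetal and ketal hydrolyse; the push–pull Ca=Cb alkene equilibrates under acid to the E isomer that places bulky C3 next to the ring oxygen, and C2 and C3 are not touched.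

**Compound list**

1 | 3,3-diethoxypropan-1-ol | CCOC(CCO)OCC | starting material
2 | 3,3-diethoxypropanal | CCOC(CC=O)OCC | intermediate
3 | 2-(3-chloropropyl)-2-methyl-1,3-dioxolane | CC1(CCCCl)OCCO1 | starting material
4 | ethyl buta-2,3-dienoate | C=C=CC(=O)OCC | starting material
5 | [3-(2-methyl-1,3-dioxolan-2-yl)propyl]magnesium chloride | CC1(CCC[Mg]Cl)OCCO1 | intermediate
6 | chloromagnesium 1,3-dienolate of ethyl 3-methylidene-6-(2-methyl-1,3-dioxolan-2-yl)hexanoate | C=C(CCCC1(C)OCCO1)C=C(OCC)O[Mg]Cl | intermediate
7 | ethyl 2-(3,3-diethoxy-1-hydroxypropyl)-3-methylidene-6-(2-methyl-1,3-dioxolan-2-yl)hexanoate | CCOC(=O)C(C(O)CC(OCC)OCC)C(=C)CCCC1(C)OCCO1 | intermediate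
8 | methanesulfonate of 7 | CCOC(=O)C(C(CC(OCC)OCC)OS(C)(=O)=O)C(=C)CCCC1(C)OCCO1 | intermediate
9 | ethyl (2E)-5,5-diethoxy-2-[5-(2-methyl-1,3-dioxolan-2-yl)pent-1-en-2-yl]pent-2-enoate | CCOC(=O)/C(=C/CC(OCC)OCC)C(=C)CCCC1(C)OCCO1 | intermediate
10 | lithium salt of 11 | [Li+].[O-]C(=O)/C(=C/CC(OCC)OCC)C(=C)CCCC1(C)OCCO1 | intermediate
11 | (2E)-5,5-diethoxy-2-[5-(2-methyl-1,3-dioxolan-2-yl)pent-1-en-2-yl]pent-2-enoic acid | OC(=O)/C(=C/CC(OCC)OCC)C(=C)CCCC1(C)OCCO1 | intermediate
12 | 2-methylbut-3-yn-2-ol | C#CC(C)(C)O | starting material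
13 | triethyl[(2-methylbut-3-yn-2-yl)oxy]silane | C#CC(C)(C)O[Si](CC)(CC)CC | intermediate
14 | N-methoxy-N-methylcarbamoyl chloride | CON(C)C(=O)Cl | starting material
15 | lithium acetylide of 13 | [Li]C#CC(C)(C)O[Si](CC)(CC)CC | intermediate
16 | N-methoxy-N,4-dimethyl-4-[(triethylsilyl)oxy]pent-2-ynamide | CON(C)C(=O)C#CC(C)(C)O[Si](CC)(CC)CC | intermediate
17 | (2Z)-N-methoxy-N,4-dimethyl-4-[(triethylsilyl)oxy]pent-2-enamide | CON(C)C(=O)/C=C\C(C)(C)O[Si](CC)(CC)CC | intermediate
18 | ethynylmagnesium bromide | C#C[Mg]Br | starting material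
19 | bromomagnesium tetrahedral adduct of 17 and 18 | C#CC(O[Mg]Br)(N(C)OC)/C=C\C(C)(C)O[Si](CC)(CC)CC | intermediate
20 | (4Z)-6-methyl-6-[(triethylsilyl)oxy]hept-4-en-1-yn-3-one | C#CC(=O)/C=C\C(C)(C)O[Si](CC)(CC)CC | intermediate
21 | (1E,4Z)-6-methyl-3-oxo-6-[(triethylsilyl)oxy]hepta-1,4-dien-1-yl (2E)-5,5-diethoxy-2-[5-(2-methyl-1,3-dioxolan-2-yl)pent-1-en-2-yl]pent-2-enoate | CCOC(OCC)C/C=C(/C(=O)O/C=C/C(=O)/C=C\C(C)(C)O[Si](CC)(CC)CC)C(=C)CCCC1(C)OCCO1 | intermediate
22 | (3R,4S)-4-(2,2-diethoxyethyl)-5-{(2Z)-4-methyl-4-[(triethylsilyl)oxy]pent-2-enoyl}-3-[5-(2-methyl-1,3-dioxolan-2-yl)pent-1-en-2-yl]-3,4-dihydro-2H-pyran-2-one | O=C1OC=C(C(=O)/C=C\C(C)(C)O[Si](CC)(CC)CC)[C@@H](CC(OCC)OCC)[C@@H]1C(=C)CCCC2(C)OCCO2 | intermediate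
23 | (3R,4S)-4-(2,2-diethoxyethyl)-5-(2-hydroxy-5,5-dimethyl-2,5-dihydrofuran-2-yl)-3-[5-(2-methyl-1,3-dioxolan-2-yl)pent-1-en-2-yl]-3,4-dihydro-2H-pyran-2-one (epimers at the hemiketal carbon) | O=C1OC=C(C2(O)C=CC(C)(C)O2)[C@@H](CC(OCC)OCC)[C@@H]1C(=C)CCCC3(C)OCCO3 | intermediate
24 | (2R,3S)-3-[(E)-(5,5-dimethylfuran-2(5H)-ylidene)(formyl)methyl]-5,5-diethoxy-2-[5-(2-methyl-1,3-dioxolan-2-yl)pent-1-en-2-yl]pentanoic acid | C=C(CCCC1(C)OCCO1)[C@H](C(=O)O)[C@H](CC(OCC)OCC)/C(C=O)=C2/C=CC(C)(C)O2 | intermediate
25 | (2R,3S)-3-[(E)-(5,5-dimethylfuran-2(5H)-ylidene)(formyl)methyl]-5-oxo-2-(6-oxohept-1-en-2-yl)pentanoic acid (CNP0150297.1) | C=C(CCCC(C)=O)[C@H](C(=O)O)[C@H](CC=O)/C(C=O)=C1/C=CC(C)(C)O1 | target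

**Step count**
Total steps: 10. Longest linear sequence: 6 (steps 1–4, 9, 10, or equally steps 5–8, 9, 10).

**Steps most likely to fail**

Step 9. The α-branched acyl azolium may turn over slowly with the triazolylidene, or it may be attacked with poor facial selectivity. The DBU equilibration may also let the 1,1-disubstituted alkene migrate into conjugation with the lactone.
Fallback: catalyst control is given up.
- The enol ester 21 is isolated after the amine stage.
- It is rearranged with the more nucleophilic achiral carbene 1,3-dimesitylimidazol-2-ylidene (from 1,3-dimesitylimidazolium chloride and KN(SiMe3)2, THF), which is the form of the reaction closest to its precedent.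
- This gives the racemic trans lactone, that is 22 together with its mirror image, the (3S,4R)-lactone F1.
- The enantiomers are separated by preparative chromatography on an amylose-based chiral stationary phase.
- The fallback sets out from 21 and returns at 22.

Step 10. In aqueous acid the hemiketal may ionise more slowly than the acetal hydrolyses. The liberated aldehyde is then captured reversibly by enol or acid functions and the mixture converges slowly. The product may also erode on prolonged acid contact.
Fallback: the events are separated, and ring P is opened first without acid.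
- From 22, LiOH (1 equiv), THF–H2O, 0 °C, followed by cold acidification to pH 5, cleaves only the activated enol ester. This gives the silyl-protected seco formyl-ketone acid F2.
- HF·pyridine in THF then removes the silyl group, and the hydroxy-1,3-dicarbonyl cyclodehydrates to 24.
- 24 is isolated and hydrolysed on its own under the mildest effective aqueous acid to give 25.
- The fallback sets out from 22 and returns at 24.

Step 2. The Grignard reagent may add to the ester carbonyl, the allenoate may oligomerise, or the dienolate may react through its γ-carbon.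
Fallback: the three bond formations are uncoupled.
- Grignard reagent 5 is coupled with diketene (NiCl2, 5 mol %, THF, −20 °C to rt; ring-opening cross-coupling at the vinylic C–O bond). This gives 3-methylidene-6-(2-methyl-1,3-dioxolan-2-yl)hexanoic acid F3.
- F3 is converted with triethyloxonium tetrafluoroborate and iPr2NEt into ethyl 3-methylidene-6-(2-methyl-1,3-dioxolan-2-yl)hexanoate F4.
- LiN(iPr)2 (THF, −78 °C) gives the lithium dienolate F5, which undergoes the kinetic α-aldol addition to 2.
- The fallback sets out from 5 and returns at 7.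

**Further compounds**

F1 | step 9 | (3S,4R)-4-(2,2-diethoxyethyl)-5-{(2Z)-4-methyl-4-[(triethylsilyl)oxy]pent-2-enoyl}-3-[5-(2-methyl-1,3-dioxolan-2-yl)pent-1-en-2-yl]-3,4-dihydro-2H-pyran-2-one | O=C1OC=C(C(=O)/C=C\C(C)(C)O[Si](CC)(CC)CC)[C@H](CC(OCC)OCC)[C@H]1C(=C)CCCC2(C)OCCO2
F2 | step 10 | 5,5-diethoxy-3-{(4Z)-6-methyl-1,3-dioxo-6-[(triethylsilyl)oxy]hept-4-en-2-yl}-2-[5-(2-methyl-1,3-dioxolan-2-yl)pent-1-en-2-yl]pentanoic acid (backbone centres as in 22, formyl-ketone carbon enolisable) | C=C(CCCC1(C)OCCO1)[C@H](C(=O)O)[C@H](CC(OCC)OCC)C(C=O)C(=O)/C=C\C(C)(C)O[Si](CC)(CC)CC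
F3 | step 2 | 3-methylidene-6-(2-methyl-1,3-dioxolan-2-yl)hexanoic acid | C=C(CCCC1(C)OCCO1)CC(=O)O
F4 | step 2 | ethyl 3-methylidene-6-(2-methyl-1,3-dioxolan-2-yl)hexanoate | C=C(CCCC1(C)OCCO1)CC(=O)OCC
F5 | step 2 | lithium 1,3-dienolate of F4 | C=C(CCCC1(C)OCCO1)C=C(OCC)O[Li]
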